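Remarks on the chemistry and notation: CH2N2 is taken as an ethereal solution made fresh from N-methyl-N-nitroso-p-toluenesulfonamide and KOH and is counted as a reagent. The sp3 carbons of the transient compounds 24 and 26 form racemic and vanish on aromatisation. In names, Ar = 3-[(E)-4-(tert-butyldimethylsilyloxy)-3-methylbut-2-en-1-yl]-4-(triisopropylsilyloxy)phenyl.

## The problem

Vogelin E (28) is an isoflavone, a chromen-4-one in which ring A is fused to pyranone ring C through C4a–C8a and ring B sits on C3, so the skeleton asks only for one aryl–vinyl bond (C3–C1') and one ring fusion. There is no stereocentre; the single stereochemical element is the E trisubstituted olefin C2''=C3'' of the 4-hydroxy-3-methylbut-2-enyl chain on C3'. Nothing else in the molecule can direct that geometry, so it has to come from a reaction that is E-selective by itself. The primary allylic alcohol lies close to O4', so acid ionises it and lets the phenol close an oxygen heterocycle. The olefin and the allylic C–O bond also forbid hydrogenolysis, and ring C opens at C2 under hot hydroxide or alkoxide, so the three phenols and the alcohol must be freed at the end without acid, hydrogen or a hard nucleophile. The enabling feature is ring A (C4a, C5, C6, C7, C8, C8a), a resorcinol whose C5 hydroxyl sits next to the fusion carbon C4a with the C7 oxygen meta to it. That is the pattern formed when a vinylketene whose vinyl unit is C8a=C4a combines with an alkoxyalkyne: the ketene carbon becomes C5–OH and the alkyne supplies C6 and C7–OR. The C2=C3 bond of a 4-pyranone can serve as that vinyl unit, so ring C, with ring B already attached, can be complete before ring A exists.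

## Retrosynthesis

**28 from 27.** Three oxygen–protecting-group bonds are cut: O4'–Si, chain O–Si and O7–CH2. All three are chosen to fall to fluoride, so acid and hydrogen are avoided. O5 needs no group because it is hydrogen-bonded to the C4 carbonyl. O7 is para to that carbonyl, a vinylogous carboxylate, so its 2-(trimethylsilyl)ethyl ether should fragment about as easily as the corresponding ester. The forward reaction must be one fluoride operation that leaves the E olefin and ring C alone.

**27 from 17 and 22.** Ring A is removed by cutting C8–C8a, C7–C8, C5–C6 and C4a–C5. The neighbouring cuts were weighed. Cutting C3–C1' on a chromone, or closing ring C onto a phloroglucinol, both start from a ring A whose two oxygens must be told apart by protecting-group work. This cut makes ring A from the two-carbon ynol ether 22 and the diazoketone 17, and delivers O5 free and O7 masked. Compound 17 is a monocyclic pyranone that already holds ring B and the finished side chain. The cascade is expected to run through ketene 23, cyclobutenone 24, dienylketene 25 and dienone 26. The forward reaction needs a Wolff rearrangement that does not disturb the pyranone chromophore, and a [2+2] addition of the right polarity.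

**17 from 13 by way of 15.** The bond between the acyl carbon (the future C5) and the diazo carbon (the future C8) is cut, which leads to carboxylic acid 15 through its chloride 16. The carboxyl carbon is then traced to the hydroxymethyl carbon of 13, with aldehyde 14 in between. Oxidising after the coupling, and not before, avoids an ester and its basic hydrolysis next to a base-sensitive pyranone. The forward steps need an oxidant that spares the olefin and silyl ethers, and an acid chloride formation that liberates no HCl.

**13 from 10 and 12.** The C3–C1' bond (pyranone C5 to aryl) is cut for a Suzuki–Miyaura coupling. It was preferred to forming this bond after ring A, because the whole of ring B with its chain then enters in one convergent step on a small triflate. Triflate 12 comes in one step from kojic acid 11, whose acidic enol hydroxyl can be sulfonylated next to the primary alcohol.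

**10 back to 1, 2 and 6.** Boronate 10 comes from bromide 9. The silyl groups are removed in turn, giving 8 and then enal 7. The C2''=C3'' double bond of 7 is cut for a cross metathesis between allylarene 5 and methacrolein 6, which brings C3'', the methyl group and C4'' in one piece and favours the E isomer. A stabilised Wittig reaction is the neighbour and is kept in reserve. Compound 5 is the silyl ether of 2-allyl-4-bromophenol 4, and the C3'–C1'' bond of 4 is cut by an aromatic Claisen rearrangement of allyl ether 3, made from 4-bromophenol 1 and allyl bromide 2. The bromine blocks the para position during the rearrangement and later marks the site for boron. O4' is masked as the triisopropylsilyl ether so that it survives aqueous base, and the chain oxygen as the tert-butyldimethylsilyl ether.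

**22 from 18 and 19.** The ynol ether is cut at the two C–Cl bonds of dichlorovinyl ether 20, with lithium acetylide 21 as the link. Compound 20 is cut at its O–C(vinyl) bond to 2-(trimethylsilyl)ethanol 18 and trichloroethylene 19. The forward chemistry must be run cold, since ynol ethers with β-hydrogens fragment on heating.

## Roads not taken

Alternative 1: The cut lies inside the side chain, at C1''–C2'' and C3''–CH3, on an intact isoflavone. Prop-2-yn-1-ol A3 would be methylaluminated with Al(CH3)3 under Cp2ZrCl2 catalysis to the (E)-alkenylalane A4. In the same flask A4 would be coupled with benzylic chloride A2 under Pd(PPh3)4 to give the tris(methoxymethyl) ether A1.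
- Merits: syn carbometalation of A3 is stereospecific, so the E geometry is fixed by mechanism. That is a firmer guarantee than the thermodynamic preference on which step 4 relies, and in this respect the alternative is better. The chain is also joined in the last C–C bond-forming event.
- Weak points: A2 is an ortho-alkoxybenzyl chloride on an electron-rich ring. It is prone to solvolysis and must itself be made from a 3'-functionalised isoflavone. The free hydroxyl of A3 consumes one equivalent of Al(CH3)3, and the excess reagent meets the chromone carbonyl and C2 of A2. Most seriously, the three acetal groups of A1 come off only with acid, the reagent class that ionises the allylic alcohol and closes a ring onto O4'.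
- Comparison: against the better olefin control, the chosen plan sets an end-game that uses fluoride only and a ring A whose oxygens need no differentiation.

Alternative 2: The cuts are C3–C1' and O1–C2, back to the 2'-hydroxychalcone A6. Tl(NO3)3 in methanol would shift ring B from the β- to the α-carbon of A6, and acid added to the same flask would close ring C to give bromo-isoflavone A5.
- Merits: this is the most thoroughly precedented entry to an isoflavone core and is built from two simple aromatic pieces. In reliability of the ring-forming step it is clearly ahead of the benzannulation proposed here.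
- Weak points: it uses a full equivalent of a highly toxic thallium salt. Ring A must enter with O5 and O7 benzylated and O2' free, which costs a selective protection. A5 still lacks the whole side chain, which has to be coupled onto the aryl bromide afterwards. The three benzyl ethers must then be removed without hydrogenating the olefin or cleaving the allylic C–O bond, which leaves only Lewis acids that endanger the allylic alcohol.
- Comparison: the chosen plan carries a complete side chain from the start and removes all protecting groups in one fluoride step. It pays for this with a less tested key step.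

Alternative 3: The cuts are C3–C4 and O1–C8a. Enamine A9 of the ring B acetaldehyde would be C-acylated by 2,4,6-trifluorobenzoyl chloride A8. Aqueous K2CO3 would then hydrolyse the enaminone and let the enolate oxygen displace an ortho fluoride, giving the 5,7-difluoroisoflavone A7.
- Merits: the plan is convergent, ring B travels with its finished chain as in the chosen plan, and the symmetry of A8 removes any regiochemical question. The skeleton is reached in fewer steps than below, and here the alternative is equal or better.
- Weak points: A7 is not yet at the right oxidation pattern, since two C–F bonds must still be exchanged for C–O by nucleophilic aromatic substitution. The first (C7, para to the carbonyl) is easy, but the ring is then deactivated for the second. The alkoxides required also add to C2 of ring C and attack aryl silyl ethers. A9 has to be made from arylacetaldehyde A10, which is prone to self-condensation.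
- Comparison: the chosen plan delivers both ring A oxygens directly, O5 free and O7 masked, and has to justify its longer route by avoiding these two late substitutions.

Key step: step 14

## Route

Step 1
Reactants: 1 4-bromophenol; 2 allyl bromide
Product: 3 1-(allyloxy)-4-bromobenzene
Conditions: K2CO3, acetone, 56 °C
Reagents that add atoms: none
Why: Williamson ether synthesis; the phenoxide displaces the allylic bromide by SN2 and O-alkylation dominates in acetone.

Step 2
Reactants: 3 1-(allyloxy)-4-bromobenzene
Product: 4 2-allyl-4-bromophenol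
Conditions: PhNEt2, 195 °C
Reagents that add atoms: none
Why: Aromatic Claisen [3,3]-sigmatropic rearrangement followed by tautomerisation; the two ortho positions are equivalent and the para position carries bromine, so a single phenol is expected.

Step 3
Reactants: 4 2-allyl-4-bromophenol
Product: 5 (2-allyl-4-bromophenoxy)triisopropylsilane
Conditions: i-Pr3SiCl, imidazole, DMF, 40 °C
Reagents that add atoms: chlorotriisopropylsilane, CC(C)[Si](Cl)(C(C)C)C(C)C
Why: Imidazole-promoted silylation of the phenol; the bulky aryl silyl ether is chosen to survive the aqueous base of step 9, and capping the phenol prevents oxa-Michael addition to the enal made in step 4.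

Step 4
Reactants: 5 (2-allyl-4-bromophenoxy)triisopropylsilane; 6 methacrolein
Product: 7 (E)-4-[5-bromo-2-(triisopropylsilyloxy)phenyl]-2-methylbut-2-enal
Conditions: 6 (8 equiv), second-generation Grubbs catalyst RuCl2(H2IMes)(PCy3)(=CHPh) (5 mol %), 1,4-benzoquinone (10 mol %), CH2Cl2, 40 °C
Reagents that add atoms: none
Why: Olefin cross metathesis of a terminal olefin with a 1,1-disubstituted enal that homodimerises slowly; the trisubstituted enal forms under thermodynamic control with the formyl group trans to the benzylic CH2, which sets the E geometry of C2''=C3'', and benzoquinone suppresses double-bond migration.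

Step 5
Reactants: 7 (E)-4-[5-bromo-2-(triisopropylsilyloxy)phenyl]-2-methylbut-2-enal
Product: 8 (E)-4-[5-bromo-2-(triisopropylsilyloxy)phenyl]-2-methylbut-2-en-1-ol
Conditions: i-Bu2AlH, CH2Cl2, −78 °C; aq. KNaC4H4O6
Reagents that add atoms: none
Why: 1,2-Reduction of the enal by an aluminium hydride at low temperature; the olefin geometry, the aryl bromide and the silyl ether are not touched.

Step 6
Reactants: 8 (E)-4-[5-bromo-2-(triisopropylsilyloxy)phenyl]-2-methylbut-2-en-1-ol
Product: 9 {[(E)-4-[5-bromo-2-(triisopropylsilyloxy)phenyl]-2-methylbut-2-en-1-yl]oxy}(tert-butyl)dimethylsilane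
Conditions: t-BuMe2SiCl, imidazole, CH2Cl2, 20 °C
Reagents that add atoms: tert-butylchlorodimethylsilane, CC(C)(C)[Si](C)(C)Cl
Why: Standard silylation of a primary alcohol; the ether masks the hydroxyl against the acid chloride and ketene chemistry of steps 11 and 14.

Step 7
Reactants: 9 {[(E)-4-[5-bromo-2-(triisopropylsilyloxy)phenyl]-2-methylbut-2-en-1-yl]oxy}(tert-butyl)dimethylsilane
Product: 10 tert-butyldimethyl{[(E)-2-methyl-4-[5-(4,4,5,5-tetramethyl-1,3,2-dioxaborolan-2-yl)-2-(triisopropylsilyloxy)phenyl]but-2-en-1-yl]oxy}silane
Conditions: B2pin2, PdCl2(dppf)·CH2Cl2 (3 mol %), KOAc, 1,4-dioxane, 85 °C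
Reagents that add atoms: bis(pinacolato)diboron, CC1(C)OB(OC1(C)C)B1OC(C)(C)C(C)(C)O1
Why: Miyaura borylation of an aryl bromide; the weak acetate base prevents onward Suzuki coupling, and silyl ethers and the trisubstituted olefin are inert to the palladium catalyst.

Step 8
Reactants: 11 kojic acid
Product: 12 6-(hydroxymethyl)-4-oxo-4H-pyran-3-yl trifluoromethanesulfonate
Conditions: PhNTf2, Et3N, DMF, 0 → 20 °C
Reagents that add atoms: N-phenylbis(trifluoromethanesulfonimide), O=S(=O)(N(c1ccccc1)S(=O)(=O)C(F)(F)F)C(F)(F)F
Why: Chemoselective O-triflation; the acidic enol hydroxyl reacts as its ammonium enolate with a mild triflimide that does not sulfonylate a neutral primary alcohol, the same selectivity as phenol over alcohol.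

Step 9
Reactants: 10 tert-butyldimethyl{[(E)-2-methyl-4-[5-(4,4,5,5-tetramethyl-1,3,2-dioxaborolan-2-yl)-2-(triisopropylsilyloxy)phenyl]but-2-en-1-yl]oxy}silane; 12 6-(hydroxymethyl)-4-oxo-4H-pyran-3-yl trifluoromethanesulfonate
Product: 13 2-(hydroxymethyl)-5-Ar-4H-pyran-4-one
Conditions: PdCl2(dppf)·CH2Cl2 (5 mol %), K3PO4, 1,4-dioxane/H2O (10:1), 70 °C
Reagents that add atoms: none
Why: Suzuki–Miyaura coupling; oxidative addition is easy at the electron-poor α-triflyloxy enone, and the reaction forms the C3–C1' bond of the isoflavone with the free hydroxymethyl group as a spectator.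

Step 10
Reactants: 13 2-(hydroxymethyl)-5-Ar-4H-pyran-4-one
Product: 15 4-oxo-5-Ar-4H-pyran-2-carboxylic acid, via pyranone-2-carbaldehyde 14 (not isolated)
Conditions: TEMPO (20 mol %), PhI(OAc)2 (2.5 equiv), MeCN/H2O (1:1), 0 → 20 °C
Reagents that add atoms: water, O
Why: Oxoammonium-mediated oxidation of a primary alcohol to the acid through aldehyde 14 and its hydrate; the oxidant leaves the trisubstituted olefin, the silyl ethers and the arene alone.

Step 11
Reactants: 15 4-oxo-5-Ar-4H-pyran-2-carboxylic acid
Product: 17 2-(2-diazoacetyl)-5-Ar-4H-pyran-4-one, via acid chloride 16 (not isolated)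
Conditions: Me2C=C(Cl)NMe2, CH2Cl2, 0 → 20 °C; then added to CH2N2 (3 equiv), Et2O, 0 °C
Reagents that add atoms: diazomethane, C=[N+]=[N-]
Why: The α-chloroenamine makes the acid chloride without liberating HCl, which protects the silyl ethers; acylation of diazomethane (the first stage of the Arndt–Eistert sequence) then gives the diazoketone, a second equivalent of CH2N2 taking up the HCl, and the diazo carbon is the future C8.

Step 12
Reactants: 18 2-(trimethylsilyl)ethanol; 19 trichloroethylene
Product: 20 {2-[(E)-1,2-dichloroethenoxy]ethyl}trimethylsilane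
Conditions: KH, THF, 0 °C; then 19, −50 → 20 °C
Reagents that add atoms: none
Why: The potassium alkoxide eliminates HCl from trichloroethylene and adds anti to the dichloroacetylene so formed, the established dichlorovinyl ether entry to alkynyl ethers from alcohols; anti addition gives the E isomer.

Step 13
Reactants: 20 {2-[(E)-1,2-dichloroethenoxy]ethyl}trimethylsilane
Product: 22 [2-(ethynyloxy)ethyl]trimethylsilane (2-(trimethylsilyl)ethoxyethyne), via lithium alkoxyacetylide 21 (not isolated)
Conditions: n-BuLi (2.3 equiv), Et2O, −78 → −40 °C; MeOH, −78 °C; distilled cold and kept as a solution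
Reagents that add atoms: none
Why: Base-induced elimination to the chloroalkynyl ether and chlorine–lithium exchange give acetylide 21, which methanol protonates to the terminal ynol ether; the material is kept cold because ynol ethers with β-hydrogens fragment by a retro-ene path on heating.

Step 14
Reactants: 17 2-(2-diazoacetyl)-5-Ar-4H-pyran-4-one; 22 [2-(ethynyloxy)ethyl]trimethylsilane
Product: 27 5-hydroxy-3-Ar-7-[2-(trimethylsilyl)ethoxy]-4H-chromen-4-one, via pyranonylketene 23 (not isolated), via pyranonylcyclobutenone 24 (not isolated), via dienylketene 25 (not isolated), via cyclohexadienone 26 (not isolated)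
Conditions: 22 (2.5 equiv), degassed ClCH2CH2Cl (0.05 M), hν (365 nm), 20 °C; then 80 °C
Reagents that add atoms: none
Why: Irradiation at 365 nm is chosen to excite the diazoketone chromophore and not the aryl-pyranone, so 17 should lose N2 with 1,2-shift of the pyranonyl group (photochemical Wolff rearrangement, forming C8–C8a) to give vinylketene 23. The nucleophilic CH terminus of ynol ether 22 attacks the electrophilic ketene carbon and the [2+2] cycloaddition closes cyclobutenone 24 (C5–C6 and C7–C8); this polarity match places the alkoxy group on C7 and not on C6. On warming, 24 opens by reversible conrotatory four-electron electrocyclic cleavage to dienylketene 25, and only the isomer with the pyranonyl group cis to the ketene carbon can react on. Thermal disrotatory six-electron electrocyclisation joins the ketene carbon to C3 of the pyranone (C4a–C5) and closes the six-membered carbocyclic ring A as dienone 26; C3 is the only free terminus of the pyranone C2=C3 unit, so no regioisomer of closure exists. Enolisation of the doubly activated C4a–H aromatises 26 to phenol 27, whose new hydroxyl is hydrogen-bonded to the C4 carbonyl and therefore slow to be acylated by remaining ketene. The closest known reaction type is the photochemical-Wolff form of the Danheiser benzannulation of aryl, heteroaryl and alkenyl diazoketones with alkoxy- and siloxyalkynes. No stereocentre is created in 27; the sp3 carbons of 24 and 26 are transient and racemic. The step needs the ketene to be captured by the electron-rich alkyne and not by the trisubstituted olefin or the silyl ethers, which the large difference in nucleophilicity and the excess of 22 should secure.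

Step 15
Reactants: 27 5-hydroxy-3-Ar-7-[2-(trimethylsilyl)ethoxy]-4H-chromen-4-one
Product: 28 Vogelin E, 5,7-dihydroxy-3-{4-hydroxy-3-[(E)-4-hydroxy-3-methylbut-2-en-1-yl]phenyl}-4H-chromen-4-one
Conditions: Bu4NF (6 equiv), THF, 0 → 50 °C; AcOH quench
Reagents that add atoms: none
Why: Fluoride cleaves both Si–O bonds, and attack at the trimethylsilyl group fragments the 2-(trimethylsilyl)ethyl ether to ethylene and the C7 phenoxide; O7 is para to the C4 carbonyl (a vinylogous carboxylate) and should leave about as readily as from the corresponding ester, and no acid or hydrogen touches the allylic alcohol or the E olefin.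

## Compound list

1 | 4-bromophenol | Oc1ccc(Br)cc1 | starting material
2 | allyl bromide | C=CCBr | starting material
3 | 1-(allyloxy)-4-bromobenzene | C=CCOc1ccc(Br)cc1 | intermediate
4 | 2-allyl-4-bromophenol | C=CCc1cc(Br)ccc1O | intermediate
5 | (2-allyl-4-bromophenoxy)triisopropylsilane | C=CCc1cc(Br)ccc1O[Si](C(C)C)(C(C)C)C(C)C | intermediate
6 | methacrolein | C=C(C)C=O | starting material
7 | (E)-4-[5-bromo-2-(triisopropylsilyloxy)phenyl]-2-methylbut-2-enal | C/C(=C\Cc1cc(Br)ccc1O[Si](C(C)C)(C(C)C)C(C)C)C=O | intermediate
8 | (E)-4-[5-bromo-2-(triisopropylsilyloxy)phenyl]-2-methylbut-2-en-1-ol | C/C(=C\Cc1cc(Br)ccc1O[Si](C(C)C)(C(C)C)C(C)C)CO | intermediate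
9 | {[(E)-4-[5-bromo-2-(triisopropylsilyloxy)phenyl]-2-methylbut-2-en-1-yl]oxy}(tert-butyl)dimethylsilane | C/C(=C\Cc1cc(Br)ccc1O[Si](C(C)C)(C(C)C)C(C)C)CO[Si](C)(C)C(C)(C)C | intermediate
10 | tert-butyldimethyl{[(E)-2-methyl-4-[5-(4,4,5,5-tetramethyl-1,3,2-dioxaborolan-2-yl)-2-(triisopropylsilyloxy)phenyl]but-2-en-1-yl]oxy}silane | C/C(=C\Cc1cc(B2OC(C)(C)C(C)(C)O2)ccc1O[Si](C(C)C)(C(C)C)C(C)C)CO[Si](C)(C)C(C)(C)C | intermediate
11 | kojic acid, 5-hydroxy-2-(hydroxymethyl)-4H-pyran-4-one | OCc1cc(=O)c(O)co1 | starting material
12 | 6-(hydroxymethyl)-4-oxo-4H-pyran-3-yl trifluoromethanesulfonate | OCc1cc(=O)c(OS(=O)(=O)C(F)(F)F)co1 | intermediate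
13 | 2-(hydroxymethyl)-5-Ar-4H-pyran-4-one | C/C(=C\Cc1cc(-c2coc(CO)cc2=O)ccc1O[Si](C(C)C)(C(C)C)C(C)C)CO[Si](C)(C)C(C)(C)C | intermediate
14 | 4-oxo-5-Ar-4H-pyran-2-carbaldehyde | C/C(=C\Cc1cc(-c2coc(C=O)cc2=O)ccc1O[Si](C(C)C)(C(C)C)C(C)C)CO[Si](C)(C)C(C)(C)C | intermediate
15 | 4-oxo-5-Ar-4H-pyran-2-carboxylic acid | C/C(=C\Cc1cc(-c2coc(C(=O)O)cc2=O)ccc1O[Si](C(C)C)(C(C)C)C(C)C)CO[Si](C)(C)C(C)(C)C | intermediate
16 | 4-oxo-5-Ar-4H-pyran-2-carbonyl chloride | C/C(=C\Cc1cc(-c2coc(C(=O)Cl)cc2=O)ccc1O[Si](C(C)C)(C(C)C)C(C)C)CO[Si](C)(C)C(C)(C)C | intermediate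
17 | 2-(2-diazoacetyl)-5-Ar-4H-pyran-4-one | C/C(=C\Cc1cc(-c2coc(C(=O)C=[N+]=[N-])cc2=O)ccc1O[Si](C(C)C)(C(C)C)C(C)C)CO[Si](C)(C)C(C)(C)C | intermediate
18 | 2-(trimethylsilyl)ethanol | C[Si](C)(C)CCO | starting material
19 | trichloroethylene | ClC=C(Cl)Cl | starting material
20 | {2-[(E)-1,2-dichloroethenoxy]ethyl}trimethylsilane | Cl/C=C(/Cl)OCC[Si](C)(C)C | intermediate
21 | lithium [2-(trimethylsilyl)ethoxy]ethynide | [Li]C#COCC[Si](C)(C)C | intermediate
22 | [2-(ethynyloxy)ethyl]trimethylsilane (2-(trimethylsilyl)ethoxyethyne) | C#COCC[Si](C)(C)C | intermediate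
23 | 2-(4-oxo-5-Ar-4H-pyran-2-yl)ethen-1-one (pyranonylketene) | C/C(=C\Cc1cc(-c2coc(C=C=O)cc2=O)ccc1O[Si](C(C)C)(C(C)C)C(C)C)CO[Si](C)(C)C(C)(C)C | intermediate
24 | 4-(4-oxo-5-Ar-4H-pyran-2-yl)-3-[2-(trimethylsilyl)ethoxy]cyclobut-2-en-1-one, racemic | C/C(=C\Cc1cc(-c2coc(C3C(=O)C=C3OCC[Si](C)(C)C)cc2=O)ccc1O[Si](C(C)C)(C(C)C)C(C)C)CO[Si](C)(C)C(C)(C)C | intermediate
25 | (3E)-4-(4-oxo-5-Ar-4H-pyran-2-yl)-3-[2-(trimethylsilyl)ethoxy]buta-1,3-dien-1-one, pyranonyl group cis to the ketene carbon | C/C(=C\Cc1cc(-c2coc(/C=C(OCC[Si](C)(C)C)\C=C=O)cc2=O)ccc1O[Si](C(C)C)(C(C)C)C(C)C)CO[Si](C)(C)C(C)(C)C | intermediate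
26 | 3-Ar-7-[2-(trimethylsilyl)ethoxy]-4aH-chromene-4,5-dione, racemic at C4a | C/C(=C\Cc1cc(C2=COC3=CC(OCC[Si](C)(C)C)=CC(=O)C3C2=O)ccc1O[Si](C(C)C)(C(C)C)C(C)C)CO[Si](C)(C)C(C)(C)C | intermediate
27 | 5-hydroxy-3-Ar-7-[2-(trimethylsilyl)ethoxy]-4H-chromen-4-one | C/C(=C\Cc1cc(-c2coc3cc(OCC[Si](C)(C)C)cc(O)c3c2=O)ccc1O[Si](C(C)C)(C(C)C)C(C)C)CO[Si](C)(C)C(C)(C)C | intermediate
28 | Vogelin E, 5,7-dihydroxy-3-{4-hydroxy-3-[(E)-4-hydroxy-3-methylbut-2-en-1-yl]phenyl}-4H-chromen-4-one | C/C(=C\Cc1cc(-c2coc3cc(O)cc(O)c3c2=O)ccc1O)CO | target

## Step count and risks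

Total step count: 15. Longest linear sequence: 12 steps (steps 1–7, 9, 10, 11, 14, 15). The pyranone branch (step 8) and the alkyne branch (steps 12, 13) are shorter.

Least certain steps:

**Step 14 (key step).** The most likely failure is competing excitation of the 4-pyranone or of product 27 at the irradiation wavelength, leading to photo-isomerisation of the pyranone ring. Dimerisation of the ketene before the alkyne captures it is the second concern. The fallback makes the same ketene without light. Diazoketone 17 would be rearranged in the dark with catalytic PhCO2Ag and Et3N in aqueous THF (silver-catalysed Wolff rearrangement, Arndt–Eistert homologation) to (4-oxo-5-Ar-4H-pyran-2-yl)acetic acid F1. Me2C=C(Cl)NMe2 would convert F1 into (4-oxo-5-Ar-4H-pyran-2-yl)acetyl chloride F2. Slow addition of Et3N to F2 and 22 at 0 °C would dehydrochlorinate it to ketene 23, which is trapped as cyclobutenone 24. Heating 24 at 80 °C rejoins the route at 27.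

**Step 11.** Diazomethane may add as a 1,3-dipole across the electron-poor C2=C3 bond of the pyranone acyl chloride, and the diazoketone may be chlorinated by HCl if mixing is poor. The fallback replaces acylation of CH2N2 by diazo transfer. Alcohol 13 would be oxidised with MnO2 to aldehyde 14, isolated this time, and treated with CH3MgBr at −78 °C to give 2-(1-hydroxyethyl)-5-Ar-4H-pyran-4-one F3. Dess–Martin periodinane would oxidise F3 to 2-acetyl-5-Ar-4H-pyran-4-one F4. Its lithium enolate (LiN(SiMe3)2, THF, −78 °C) would be trifluoroacetylated with CF3CO2CH2CF3 to 4,4,4-trifluoro-1-(4-oxo-5-Ar-4H-pyran-2-yl)butane-1,3-dione F5. Detrifluoroacetylative diazo transfer to F5 with CH3SO2N3, Et3N and water returns to 17.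

**Step 4.** A ruthenium hydride may move the allyl double bond into conjugation with the arene before metathesis, 5 may self-metathesise, or E selectivity may be incomplete. The fallback builds the olefin by a Wittig reaction. Oxidative cleavage of 5 (catalytic OsO4, NaIO4, 2,6-lutidine, aqueous dioxane) would give 2-[5-bromo-2-(triisopropylsilyloxy)phenyl]acetaldehyde F6. The stabilised ylide ethyl 2-(triphenylphosphoranylidene)propanoate would convert F6 E-selectively into ethyl (E)-4-[5-bromo-2-(triisopropylsilyloxy)phenyl]-2-methylbut-2-enoate F7. Reduction of F7 with i-Bu2AlH (2.2 equiv) rejoins the route at 8.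

**Step 8.** The primary hydroxyl may be sulfonylated as well, conversion may be low because kojic acid dissolves poorly, and the triflate may later be lost by hydrolysis in step 9. The fallback carries the future carboxyl carbon as an ester. Kojic acid 11 would be oxidised with O2 over Pd/C in aqueous NaOH to comenic acid F8 and esterified (MeOH, H2SO4) to methyl comenate F9. Tf2O and pyridine would convert F9 into methyl 4-oxo-5-(trifluoromethylsulfonyloxy)-4H-pyran-2-carboxylate F10. Suzuki–Miyaura coupling of F10 with 10 under the conditions of step 9 would give methyl 4-oxo-5-Ar-4H-pyran-2-carboxylate F11. LiOH in aqueous THF at 0 °C would hydrolyse F11 to acid 15, where the route is rejoined; steps 8–10 are replaced.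

## Further compounds

F1 | step 14 | (4-oxo-5-Ar-4H-pyran-2-yl)acetic acid | C/C(=C\Cc1cc(-c2coc(CC(=O)O)cc2=O)ccc1O[Si](C(C)C)(C(C)C)C(C)C)CO[Si](C)(C)C(C)(C)C
F2 | step 14 | (4-oxo-5-Ar-4H-pyran-2-yl)acetyl chloride | C/C(=C\Cc1cc(-c2coc(CC(=O)Cl)cc2=O)ccc1O[Si](C(C)C)(C(C)C)C(C)C)CO[Si](C)(C)C(C)(C)C
F3 | step 11 | 2-(1-hydroxyethyl)-5-Ar-4H-pyran-4-one, racemic | C/C(=C\Cc1cc(-c2coc(C(C)O)cc2=O)ccc1O[Si](C(C)C)(C(C)C)C(C)C)CO[Si](C)(C)C(C)(C)C
F4 | step 11 | 2-acetyl-5-Ar-4H-pyran-4-one | C/C(=C\Cc1cc(-c2coc(C(C)=O)cc2=O)ccc1O[Si](C(C)C)(C(C)C)C(C)C)CO[Si](C)(C)C(C)(C)C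
F5 | step 11 | 4,4,4-trifluoro-1-(4-oxo-5-Ar-4H-pyran-2-yl)butane-1,3-dione | C/C(=C\Cc1cc(-c2coc(C(=O)CC(=O)C(F)(F)F)cc2=O)ccc1O[Si](C(C)C)(C(C)C)C(C)C)CO[Si](C)(C)C(C)(C)C
F6 | step 4 | 2-[5-bromo-2-(triisopropylsilyloxy)phenyl]acetaldehyde | O=CCc1cc(Br)ccc1O[Si](C(C)C)(C(C)C)C(C)C
F7 | step 4 | ethyl (E)-4-[5-bromo-2-(triisopropylsilyloxy)phenyl]-2-methylbut-2-enoate | CCOC(=O)/C(C)=C/Cc1cc(Br)ccc1O[Si](C(C)C)(C(C)C)C(C)C
F8 | step 8 | comenic acid, 5-hydroxy-4-oxo-4H-pyran-2-carboxylic acid | O=C(O)c1cc(=O)c(O)co1
F9 | step 8 | methyl comenate, methyl 5-hydroxy-4-oxo-4H-pyran-2-carboxylate | COC(=O)c1cc(=O)c(O)co1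
F10 | step 8 | methyl 4-oxo-5-(trifluoromethylsulfonyloxy)-4H-pyran-2-carboxylate | COC(=O)c1cc(=O)c(OS(=O)(=O)C(F)(F)F)co1
F11 | step 8 | methyl 4-oxo-5-Ar-4H-pyran-2-carboxylate | C/C(=C\Cc1cc(-c2coc(C(=O)OC)cc2=O)ccc1O[Si](C(C)C)(C(C)C)C(C)C)CO[Si](C)(C)C(C)(C)C
A1 | alternative 1 | 5,7-bis(methoxymethoxy)-3-{3-[(E)-4-hydroxy-3-methylbut-2-en-1-yl]-4-(methoxymethoxy)phenyl}-4H-chromen-4-one | C/C(=C\Cc1cc(-c2coc3cc(OCOC)cc(OCOC)c3c2=O)ccc1OCOC)CO
A2 | alternative 1 | 3-[3-(chloromethyl)-4-(methoxymethoxy)phenyl]-5,7-bis(methoxymethoxy)-4H-chromen-4-one | ClCc1cc(-c2coc3cc(OCOC)cc(OCOC)c3c2=O)ccc1OCOC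
A3 | alternative 1 | prop-2-yn-1-ol | C#CCO
A4 | alternative 1 | [(E)-3-(dimethylalumanyloxy)-2-methylprop-1-en-1-yl]dimethylalumane | C/C(=C\[Al](C)C)CO[Al](C)C
A5 | alternative 2 | 5,7-bis(benzyloxy)-3-(4-benzyloxy-3-bromophenyl)-4H-chromen-4-one | O=c1c(-c2ccc(OCc3ccccc3)c(Br)c2)coc2cc(OCc3ccccc3)cc(OCc3ccccc3)c12
A6 | alternative 2 | (E)-1-[2,4-bis(benzyloxy)-6-hydroxyphenyl]-3-(4-benzyloxy-3-bromophenyl)prop-2-en-1-one | O=C(/C=C/c1ccc(OCc2ccccc2)c(Br)c1)c1c(O)cc(OCc2ccccc2)cc1OCc1ccccc1
A7 | alternative 3 | 5,7-difluoro-3-{3-[(E)-3-methyl-4-(triisopropylsilyloxy)but-2-en-1-yl]-4-(triisopropylsilyloxy)phenyl}-4H-chromen-4-one | C/C(=C\Cc1cc(-c2coc3cc(F)cc(F)c3c2=O)ccc1O[Si](C(C)C)(C(C)C)C(C)C)CO[Si](C(C)C)(C(C)C)C(C)C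
A8 | alternative 3 | 2,4,6-trifluorobenzoyl chloride | O=C(Cl)c1c(F)cc(F)cc1F
A9 | alternative 3 | 1-[(E)-2-{3-[(E)-3-methyl-4-(triisopropylsilyloxy)but-2-en-1-yl]-4-(triisopropylsilyloxy)phenyl}ethenyl]pyrrolidine | C/C(=C\Cc1cc(/C=C/N2CCCC2)ccc1O[Si](C(C)C)(C(C)C)C(C)C)CO[Si](C(C)C)(C(C)C)C(C)C
A10 | alternative 3 | 2-{3-[(E)-3-methyl-4-(triisopropylsilyloxy)but-2-en-1-yl]-4-(triisopropylsilyloxy)phenyl}acetaldehyde | C/C(=C\Cc1cc(CC=O)ccc1O[Si](C(C)C)(C(C)C)C(C)C)CO[Si](C(C)C)(C(C)C)C(C)C
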